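Conventions: Ar′ = 4-(tert-butyldimethylsilyloxy)phenyl. Ring atoms are O1, C2 (aryl), C3 (side chain), C4 (OH), C5, C6 (arylethyl). Side chain atoms are C1′=C2′ (styrene), C3′ (bonded to C3) and C5′ (carbinol).

Assumption 1: the SMILES decodes as 2S,3S,4S,6S,3′S,5′S with a 1′E alkene. That is 2,6-cis, 2,3-trans and 3,4-cis, so the 4-OH is axial.

Assumption 2: compounds 1, 2, 4, 7, 9 and 13 are purchasable. Ligands and catalysts are not counted as steps.

## Retrosynthetic overview

1. No Prins disconnection. The C2 aryl group goes on last, as in a C-aryl glycoside: ArLi adds to δ-lactone 17, then axial hydride reduction of the oxocarbenium ion sets C2.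
2. The only ring-forming event is lactonisation of seco-acid 16 (O1–C2 bond). It comes after C3, C4, C6, C3′ and C5′ are already in place.
3. Key step: one dianionic Ireland–Claisen rearrangement of β-hydroxy ester 15 makes the C3–C3′ bond. It sets C3, C3′ and the E-styrene by 1,3-chirality transfer from a sacrificial benzylic carbinol.
4. Ester 15 comes from allylic alcohol 8 and β-lactone 14 by strain-driven acyl transfer.
5. Both 8 and 14 come from one aldehyde, 3. Iodide 1 is used twice (steps 1 and 12).

## Route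

**Step 1**
Reactants: 1 tert-butyl(4-iodophenoxy)dimethylsilane; 2 allyl alcohol
Product: 3 3-Ar′-propanal
Conditions: Pd(OAc)2 (3 mol %), n-Bu4NCl, NaHCO3, DMF, 40 °C
Reagents that add atoms: none (both partners are numbered reactants)
Why: Jeffery–Heck arylation of allyl alcohol, in which terminal carbopalladation, β-H elimination toward the carbinol and tautomerisation give the 3-arylpropanal under bicarbonate conditions that spare the aryl silyl ether; no stereocentre is formed.

**Step 2**
Reactants: 3; 4 allenyltributylstannane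
Product: 5 (S)-1-Ar′-hex-5-yn-3-ol
Conditions: (R)-BINOL/Ti(OiPr)4 (20 mol %), 4 Å MS, CH2Cl2, −20 °C
Reagents that add atoms: allenyltributylstannane (4), C=C=C[Sn](CCCC)(CCCC)CCCC
Why: Keck-type catalytic asymmetric propargylation (SE2′ addition of the allenylstannane), in which the (R)-BINOL–Ti complex directs Re-face attack to give the S carbinol that becomes C5′.

**Step 3**
Reactants: 5
Product: 6 (S)-3-(TBSO)-1-Ar′-hex-5-yne
Conditions: TBSCl, imidazole, DMF, rt
Reagents that add atoms: TBSCl, CC(C)(C)[Si](C)(C)Cl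
Why: Standard silylation installs a group on O5′ that survives B/Zn reagents, LDA, mild acid, ArLi and BF3 and is removed with the phenol silyl ethers at the end; the stereocentre is untouched.

**Step 4**
Reactants: 6; 7 4-(tert-butyldimethylsilyloxy)benzaldehyde
Product: 8 (1S,2E,5S)-5-(TBSO)-1,7-bis(Ar′)hept-2-en-1-ol
Conditions: Cy2BH, toluene, 0 °C to rt; Me2Zn, (−)-MIB (5 mol %), −78 °C; then 7, −20 to 0 °C
Reagents that add atoms: none (the borane supplies H only)
Why: Oppolzer-type hydroboration, B-to-Zn transmetalation and amino-alcohol-catalysed alkenylzinc addition, in which syn hydroboration fixes the E-alkene and (−)-MIB directs Si-face attack on the aryl aldehyde to give the sacrificial 1S carbinol.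

**Step 5**
Reactants: 3; 9 allyltributylstannane
Product: 10 (S)-1-Ar′-hex-5-en-3-ol
Conditions: (R)-BINOL/Ti(OiPr)4 (10 mol %), 4 Å MS, CH2Cl2, −20 °C
Reagents that add atoms: allyltributylstannane (9), C=CC[Sn](CCCC)(CCCC)CCCC
Why: Keck asymmetric allylation with the same catalyst and facial sense as step 2 sets the S carbinol that becomes C6.

**Step 6**
Reactants: 10
Product: 11 (S)-3-(triethylsilyloxy)-1-Ar′-hex-5-ene
Conditions: TESCl, imidazole, CH2Cl2, 0 °C
Reagents that add atoms: TESCl, CC[Si](CC)(CC)Cl
Why: Silylation with TES, which is about 100 times more acid-labile than TBS, so that O6 alone can be released in step 11.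

**Step 7**
Reactants: 11
Product: 12 (3S)-3-(triethylsilyloxy)-5-Ar′-pentanal
Conditions: O3, CH2Cl2, −78 °C (Sudan III end point); PPh3
Reagents that add atoms: ozone, [O-][O+]=O
Why: Ozonolysis with reductive work-up cleaves the terminal alkene much faster than ozone attacks the silyloxyarene, and the indicator prevents over-oxidation.

**Step 8**
Reactants: 12; 13 acetyl bromide
Product: 14 (4S)-4-[(2S)-2-(triethylsilyloxy)-4-Ar′-butyl]oxetan-2-one
Conditions: i-Pr2NEt, Al(III) complex of the (S)-valine-derived bis(triflamide) triamine (15 mol %), CH2Cl2, −50 °C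
Reagents that add atoms: acetyl bromide (13), CC(=O)Br (delivers ketene, C2H2O)
Why: Catalytic asymmetric acyl halide–aldehyde cyclocondensation (ketene–aldehyde [2+2]), in which the catalyst enantiomer that gives 4S lactones from hydrocinnamaldehyde-type aldehydes sets C4 (S), 1,3-syn to O6, under catalyst control.

**Step 9**
Reactants: 8; 14
Product: 15 (1S,2E,5S)-5-(TBSO)-1,7-bis(Ar′)hept-2-en-1-yl (3S,5S)-3-hydroxy-5-(triethylsilyloxy)-7-Ar′-heptanoate
Conditions: 8, n-BuLi (1.0 equiv), THF, −78 °C; add 14, −78 to −30 °C; pH 7 buffer; Et3N-deactivated silica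
Reagents that add atoms: none
Why: Acyl–oxygen ring opening of a β-lactone by a hard lithium alkoxide, driven by strain release, gives the free β-hydroxy ester without acid, heat or carbodiimide, which the ionisable benzylic/allylic C–O bond would not tolerate; no stereocentre is touched.

**Step 10 (key step)**
Reactants: 15
Product: 16 (2S,3S,5S)-2-[(1E,3S,5S)-5-(TBSO)-1,7-bis(Ar′)hept-1-en-3-yl]-3-hydroxy-5-(triethylsilyloxy)-7-Ar′-heptanoic acid
Conditions: LDA (2.4 equiv), THF, −78 to −40 °C; TMSCl/Et3N, −78 °C to rt; 5 % aq. citric acid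
Reagents that add atoms: none in the isolated product (TMSCl, C[Si](C)(C)Cl, is incorporated only transiently and hydrolysed on work-up)
Why: Dianionic Ireland–Claisen rearrangement, in which Li chelation between the C4 alkoxide and the enolate oxygen fixes the Z(O)-enolate and blocks β-elimination, and the chair transition state with the C1′ aryl group equatorial relays the 1′S configuration suprafacially to C3′ (S) and C3 (S) (3,3′-syn and 3,4-anti, matched with the Fráter–Seebach facial bias) while forming the E-styrene.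

**Step 11**
Reactants: 16
Product: 17 (3S,4S,6S)-3-[(1E,3S,5S)-5-(TBSO)-1,7-bis(Ar′)hept-1-en-3-yl]-4-hydroxy-6-(2-Ar′-ethyl)oxan-2-one
Conditions: PPTS (0.3 equiv), CH2Cl2/MeOH, rt; then toluene, 40 °C
Reagents that add atoms: none
Why: Selective acidic TES solvolysis followed by spontaneous δ-lactonisation closes the ring through O6 only, because O5′ stays TBS-protected and O4 could give only a β-lactone, and any O6-to-O4 silyl migration from steps 9–10 is erased here.

**Step 12**
Reactants: 17; 1 tert-butyl(4-iodophenoxy)dimethylsilane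
Product: 18 the C2 hemiketal (2-Ar′-2-hydroxy-oxane, anomer mixture in equilibrium with the open δ-hydroxy aryl ketone), otherwise as 17
Conditions: 1 (2.4 equiv), t-BuLi (4.8 equiv), Et2O, −78 °C; add 17 in THF, −78 °C; AcOH quench at −78 °C; use crude
Reagents that add atoms: none beyond reactant 1 (iodine is lost)
Why: 1,2-Addition of an aryllithium to a δ-lactone stops at the lithium hemiketal at −78 °C (C-aryl glycoside tactic), and the first equivalent of ArLi converts O4–H into an alkoxide that cannot leave by E1cB, so C3 and C4 are preserved.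

**Step 13**
Reactants: 18
Product: 19 (2S,3S,4S,6S)-2-Ar′-3-[(1E,3S,5S)-5-(TBSO)-1,7-bis(Ar′)hept-1-en-3-yl]-6-(2-Ar′-ethyl)oxan-4-ol
Conditions: Et3SiH (10 equiv), BF3·OEt2 (3 equiv), CH2Cl2/MeCN, −78 to −30 °C
Reagents that add atoms: none (the silane supplies H only)
Why: Kishi-type ionic reduction, in which the aryl-stabilised oxocarbenium half-chair (C3 and C6 groups pseudo-equatorial, C4–O pseudo-axial, its electronically preferred position) takes hydride along the axial trajectory and so places the aryl group equatorial (2S; 2,6-cis and 2,3-trans).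

**Step 14**
Reactants: 19
Product: 20 blepharocalyxin C
Conditions: TBAF/AcOH (1:1, 8 equiv), THF, 0 °C to rt
Reagents that add atoms: none
Why: Buffered fluoride desilylation removes all five TBS groups without generating free phenoxide or strong acid, either of which could open the p-hydroxybenzylic C2–O1 bond through a quinone methide.

Stereocentre origins:

| Centre | Set in step |
|---|---|
| C5′ | 2 |
| C1′ (sacrificial, consumed in step 10) | 4 |
| C6 | 5 |
| C4 | 8 |
| C3, C3′ and the E-alkene | 10 |
| C2 | 13 |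

## Compound list

1 | tert-butyl(4-iodophenoxy)dimethylsilane | Ic1ccc(O[Si](C)(C)C(C)(C)C)cc1 | starting material
2 | allyl alcohol | OCC=C | starting material
3 | 3-Ar′-propanal | O=CCCc1ccc(O[Si](C)(C)C(C)(C)C)cc1 | intermediate
4 | allenyltributylstannane | C=C=C[Sn](CCCC)(CCCC)CCCC | starting material
5 | (S)-1-Ar′-hex-5-yn-3-ol | C#CC[C@@H](O)CCc1ccc(O[Si](C)(C)C(C)(C)C)cc1 | intermediate
6 | TBS ether of 5 | C#CC[C@@H](O[Si](C)(C)C(C)(C)C)CCc1ccc(O[Si](C)(C)C(C)(C)C)cc1 | intermediate
7 | 4-(TBSO)benzaldehyde | O=Cc1ccc(O[Si](C)(C)C(C)(C)C)cc1 | starting material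
8 | (1S,2E,5S)-allylic alcohol | O[C@H](c1ccc(O[Si](C)(C)C(C)(C)C)cc1)/C=C/C[C@@H](O[Si](C)(C)C(C)(C)C)CCc1ccc(O[Si](C)(C)C(C)(C)C)cc1 | intermediate
9 | allyltributylstannane | C=CC[Sn](CCCC)(CCCC)CCCC | starting material
10 | (S)-1-Ar′-hex-5-en-3-ol | C=CC[C@@H](O)CCc1ccc(O[Si](C)(C)C(C)(C)C)cc1 | intermediate
11 | TES ether of 10 | C=CC[C@@H](O[Si](CC)(CC)CC)CCc1ccc(O[Si](C)(C)C(C)(C)C)cc1 | intermediate
12 | (3S)-3-(TESO)-5-Ar′-pentanal | O=CC[C@@H](O[Si](CC)(CC)CC)CCc1ccc(O[Si](C)(C)C(C)(C)C)cc1 | intermediate
13 | acetyl bromide | CC(=O)Br | starting material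
14 | (4S)-β-lactone | O=C1C[C@H](C[C@@H](O[Si](CC)(CC)CC)CCc2ccc(O[Si](C)(C)C(C)(C)C)cc2)O1 | intermediate
15 | β-hydroxy allylic ester | O=C(C[C@@H](O)C[C@@H](O[Si](CC)(CC)CC)CCc1ccc(O[Si](C)(C)C(C)(C)C)cc1)O[C@H](c1ccc(O[Si](C)(C)C(C)(C)C)cc1)/C=C/C[C@@H](O[Si](C)(C)C(C)(C)C)CCc1ccc(O[Si](C)(C)C(C)(C)C)cc1 | intermediate
16 | Claisen seco-acid | CC(C)(C)[Si](C)(C)Oc1ccc(/C=C/[C@H](C[C@@H](O[Si](C)(C)C(C)(C)C)CCc2ccc(O[Si](C)(C)C(C)(C)C)cc2)[C@H](C(=O)O)[C@@H](O)C[C@@H](O[Si](CC)(CC)CC)CCc2ccc(O[Si](C)(C)C(C)(C)C)cc2)cc1 | intermediate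
17 | hydroxy-δ-lactone | CC(C)(C)[Si](C)(C)Oc1ccc(/C=C/[C@H](C[C@@H](O[Si](C)(C)C(C)(C)C)CCc2ccc(O[Si](C)(C)C(C)(C)C)cc2)[C@@H]2C(=O)O[C@@H](CCc3ccc(O[Si](C)(C)C(C)(C)C)cc3)C[C@@H]2O)cc1 | intermediate
18 | C2 aryl hemiketal (C2 unassigned) | CC(C)(C)[Si](C)(C)Oc1ccc(/C=C/[C@H](C[C@@H](O[Si](C)(C)C(C)(C)C)CCc2ccc(O[Si](C)(C)C(C)(C)C)cc2)[C@@H]2C(O)(c3ccc(O[Si](C)(C)C(C)(C)C)cc3)O[C@@H](CCc3ccc(O[Si](C)(C)C(C)(C)C)cc3)C[C@@H]2O)cc1 | intermediate
19 | penta-TBS blepharocalyxin C | CC(C)(C)[Si](C)(C)Oc1ccc(/C=C/[C@H](C[C@@H](O[Si](C)(C)C(C)(C)C)CCc2ccc(O[Si](C)(C)C(C)(C)C)cc2)[C@@H]2[C@@H](c3ccc(O[Si](C)(C)C(C)(C)C)cc3)O[C@@H](CCc3ccc(O[Si](C)(C)C(C)(C)C)cc3)C[C@@H]2O)cc1 | intermediate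
20 | blepharocalyxin C | Oc1ccc(/C=C/[C@H](C[C@@H](O)CCc2ccc(O)cc2)[C@@H]2[C@@H](c3ccc(O)cc3)O[C@@H](CCc3ccc(O)cc3)C[C@@H]2O)cc1 | target

## Totals

Total steps: 14.
Longest linear sequence: 11 (steps 1, then 5 to 14).

## Three steps most likely to fail

1. **Step 10.** The p-silyloxybenzylic/allylic ester may ionise or lose ketene, or react through a boat transition state.
   Fallback: take the aryl group out of the rearrangement.
   - Convert 6 into the primary (E)-allylic alcohol (lithiation, paraformaldehyde, then Red-Al) and acylate it with 14.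
   - Let the chelated dianion alone control facial selectivity (Fráter–Seebach sense). This gives a terminal vinyl group at C3′.
   - Install the E-styrene afterwards by Heck coupling with iodide 1.

2. **Step 13.** Hydride must arrive syn to the axial C4 oxygen. Competing paths are glycal formation followed by Ferrier loss of O4, O5′ participation, and ionic hydrogenation of the styrene.
   Fallback: replace kinetic C–H bond formation with thermodynamic C–O bond formation.
   - Reduce the open keto form of 18 with NaBH4 to the benzylic 1,5-diol.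
   - Close the ring by catalytic acid (TsOH or FeCl3) SN1 etherification through the p-silyloxybenzyl cation, which equilibrates to the isomer with C2, C3 and C6 substituents equatorial.

3. **Step 9.** The product alkoxide may compete for the β-lactone and oligomerise, the β-lactone may undergo E1cB opening, or TES may migrate.
   Fallback: abandon the β-lactone and dianion pairing.
   - Run a thiazolidinethione (Nagao-type) acetate aldol on 12 and protect O4 as TES.
   - Transfer the acyl group to the lithium alkoxide of 8.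
   - Run a conventional mono-anionic Ireland–Claisen (LiHMDS, THF/DMPU, TMSCl) on the β-silyloxy ester. Step 11 then removes both TES groups.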